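**Plan**
1. Retrosynthetic cuts: first the bond between the carbinol carbon and its aryl ring (aldehyde + aryl Grignard); then, in one event, ring bonds O1–C2 and C3–C4 of the tetrahydrofuran together with the bond between the benzylic carbon and its aryl ring.
2. Enabling feature: ring O1 lies between two unsubstituted CH2 groups (C2, C5); C3 carries a carbon that can be taken back to carboxyl level; C4 carries an ArCH2 group. So O1–C5–C4–CH(benzylic) maps onto propargyl alcohol, C2–C3 onto a methylidenemalonate, and the aryl onto an aryl iodide.
3. Forward: the ring is made first from three achiral components (oxa-Michael addition, 5-exo-dig carbopalladation, aryl coupling); the helper ester leaves by Krapcho reaction and the alkene moves into the ring; the chain is finished by aldehyde formation and aryl addition.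
4. Stereochemistry: cis C3/C4 from syn addition of H2 to the ring alkene of the 2,5-dihydrofuran acid, absolute sense from the BINAP ligand on ruthenium; the carbinol centre from Felkin–Anh (and chelate) controlled Grignard addition to the C3 aldehyde.
5. Both aryl rings come from one benzyl-protected iodide; the benzyl ethers are removed last by hydrogenolysis.

Key step: step 2

Assumption: diethyl 2-methylidenepropanedioate (4) is used as the commercial monomer, distilled just before use because it oligomerises on storage.

**Step 1**
Reactants: 1 5-iodo-2-methoxyphenol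
Product: 2 2-(benzyloxy)-4-iodo-1-methoxybenzene
Conditions: BnBr, K2CO3, DMF, rt
Reagents that add atoms: benzyl bromide, BrCc1ccccc1
Why: Williamson etherification of the phenoxide with benzyl bromide should be clean, since the aryl iodide is inert to carbonate base.

**Step 2**
Reactants: 2 2-(benzyloxy)-4-iodo-1-methoxybenzene; 3 prop-2-yn-1-ol; 4 diethyl 2-methylidenepropanedioate
Product: 7 diethyl (4Z)-4-[3-(benzyloxy)-4-methoxybenzylidene]dihydrofuran-3,3(2H)-dicarboxylate, via lithium prop-2-yn-1-olate 5 (not isolated), via lithium malonate enolate 6 (not isolated)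
Conditions: 3, n-BuLi (1.0 equiv), THF, −78 °C; 4 added slowly, −78 to 0 °C; then 2, Pd(PPh3)4 (5 mol %), DMSO, rt
Reagents that add atoms: none
Why: Alkoxide 5 adds to the unsubstituted CH2 terminus of the doubly activated alkene 4 (oxa-Michael) to make the O–CH2 bond and enolate 6; oxidative addition of 2 to zerovalent palladium gives an arylpalladium iodide that binds the alkyne, the enolate carbon attacks the internal alkyne carbon anti to palladium to make the ring C–C bond, and reductive elimination joins the aryl group to the vinyl carbon. The closest known reaction type is the palladium-mediated three-component coupling of propargyl alkoxides, alkylidene malonates and aryl halides (conjugate addition, carbopalladative cyclisation, coupling). The tetrahydrofuran ring closes in the 5-exo-dig mode. No stereocentre arises, because 7 is achiral; the Z alkene geometry follows from anti addition across the alkyne and is erased in step 3. The step needs one O-addition per molecule of 4 without anionic oligomerisation of 4, and ring closure in preference to direct aryl–alkyne or aryl–malonate coupling; slow inverse addition of 4 to a full equivalent of 5 at −78 °C should secure the first, and the intramolecular five-membered closure of a soft malonate carbon onto the palladium-bound alkyne the second.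

**Step 3**
Reactants: 7 diethyl (4Z)-4-[3-(benzyloxy)-4-methoxybenzylidene]dihydrofuran-3,3(2H)-dicarboxylate
Product: 9 ethyl 4-[3-(benzyloxy)-4-methoxybenzyl]-2,5-dihydrofuran-3-carboxylate, via exocyclic alkene monoester 8 (not isolated)
Conditions: LiCl, H2O, DMSO, 150 °C; then DBU (0.3 equiv), 60 °C
Reagents that add atoms: none
Why: Krapcho dealkoxycarbonylation (chloride attack on one ethyl group, loss of CO2, protonation of the dienolate) gives 8, and DBU should move the alkene through the same dienolate into the ring, where a tetrasubstituted endocyclic alkene conjugated to the ester is favoured over the exocyclic arylidene.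

**Step 4**
Reactants: 9 ethyl 4-[3-(benzyloxy)-4-methoxybenzyl]-2,5-dihydrofuran-3-carboxylate
Product: 10 4-[3-(benzyloxy)-4-methoxybenzyl]-2,5-dihydrofuran-3-carboxylic acid
Conditions: LiOH·H2O, THF/H2O, rt; then 1 M HCl
Reagents that add atoms: lithium hydroxide, [Li+].[OH-]
Why: Ester saponification under mild conditions should leave the benzyl ethers and the ring intact, since ring opening by β-elimination would be the reverse of a disfavoured 5-endo-trig closure.

**Step 5**
Reactants: 10 4-[3-(benzyloxy)-4-methoxybenzyl]-2,5-dihydrofuran-3-carboxylic acid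
Product: 11 (3S,4R)-4-[3-(benzyloxy)-4-methoxybenzyl]tetrahydrofuran-3-carboxylic acid
Conditions: Ru(OAc)2[(R)-BINAP] (1 mol %), H2 (60 bar), MeOH, 50 °C
Reagents that add atoms: none
Why: Carboxylate-directed asymmetric hydrogenation of a tetrasubstituted α,β-unsaturated acid by a divalent ruthenium BINAP dicarboxylate delivers both hydrogens to one face of the ring alkene, so C3 and C4 are set together as cis and the ligand selects the face, while the benzyl ethers are untouched by the homogeneous catalyst.

**Step 6**
Reactants: 11 (3S,4R)-4-[3-(benzyloxy)-4-methoxybenzyl]tetrahydrofuran-3-carboxylic acid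
Product: 12 {(3R,4R)-4-[3-(benzyloxy)-4-methoxybenzyl]tetrahydrofuran-3-yl}methanol
Conditions: BH3·THF, THF, 0 °C to rt; then H2O
Reagents that add atoms: none
Why: Borane reduces the carboxylic acid chemoselectively through acyloxyboranes without forming an enolate, so the cis C3 centre should be kept (the descriptor changes only because the substituent priorities change).

**Step 7**
Reactants: 12 {(3R,4R)-4-[3-(benzyloxy)-4-methoxybenzyl]tetrahydrofuran-3-yl}methanol
Product: 13 (3S,4R)-4-[3-(benzyloxy)-4-methoxybenzyl]tetrahydrofuran-3-carbaldehyde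
Conditions: Dess–Martin periodinane, CH2Cl2, 0 °C to rt
Reagents that add atoms: none
Why: Dess–Martin oxidation of the primary alcohol is neutral and fast, so the cis α-centre of the aldehyde should not epimerise; the aldehyde is used at once.

**Step 8**
Reactants: 13 (3S,4R)-4-[3-(benzyloxy)-4-methoxybenzyl]tetrahydrofuran-3-carbaldehyde; 2 2-(benzyloxy)-4-iodo-1-methoxybenzene
Product: 15 (S)-[3-(benzyloxy)-4-methoxyphenyl]{(3S,4R)-4-[3-(benzyloxy)-4-methoxybenzyl]tetrahydrofuran-3-yl}methanol, via arylmagnesium iodide 14 (not isolated)
Conditions: 2, Mg, THF, rt; then 13, THF, −78 °C; aq NH4Cl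
Reagents that add atoms: none
Why: Grignard addition under Felkin–Anh control, with the branched C4 ring carbon (carrying the cis arylmethyl group) anti to the incoming aryl and the nucleophile passing the C3 hydrogen, which is also the open face of a magnesium chelate between the aldehyde oxygen and O1, should give mainly the S carbinol, and −78 °C should keep the C3 centre from enolising.

**Step 9**
Reactants: 15 (S)-[3-(benzyloxy)-4-methoxyphenyl]{(3S,4R)-4-[3-(benzyloxy)-4-methoxybenzyl]tetrahydrofuran-3-yl}methanol
Product: 16 (S)-(3-hydroxy-4-methoxyphenyl)[(3S,4R)-4-(3-hydroxy-4-methoxybenzyl)tetrahydrofuran-3-yl]methanol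
Conditions: H2 (1 atm), 10% Pd/C, EtOAc, rt
Reagents that add atoms: none
Why: Hydrogenolysis of the two aryl benzyl ethers over palladium on carbon is much faster than cleavage of the secondary benzylic C–OH bond under neutral conditions at 1 atm, so the carbinol and all three stereocentres should survive if the reaction is stopped at full debenzylation.

**Compound list**
1 | 5-iodo-2-methoxyphenol | COc1ccc(I)cc1O | starting material
2 | 2-(benzyloxy)-4-iodo-1-methoxybenzene | COc1ccc(I)cc1OCc1ccccc1 | intermediate
3 | prop-2-yn-1-ol | OCC#C | starting material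
4 | diethyl 2-methylidenepropanedioate | C=C(C(=O)OCC)C(=O)OCC | starting material
5 | lithium prop-2-yn-1-olate (not isolated) | [Li+].[O-]CC#C | intermediate
6 | lithium enolate of diethyl 2-[(prop-2-yn-1-yloxy)methyl]propanedioate (not isolated) | [Li+].CCOC(=O)[C-](COCC#C)C(=O)OCC | intermediate
7 | diethyl (4Z)-4-[3-(benzyloxy)-4-methoxybenzylidene]dihydrofuran-3,3(2H)-dicarboxylate | CCOC(=O)C1(C(=O)OCC)COC/C1=C\c1ccc(OC)c(OCc2ccccc2)c1 | intermediate
8 | ethyl (4Z)-4-[3-(benzyloxy)-4-methoxybenzylidene]tetrahydrofuran-3-carboxylate, racemic (not isolated) | CCOC(=O)C1COC/C1=C\c1ccc(OC)c(OCc2ccccc2)c1 | intermediate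
9 | ethyl 4-[3-(benzyloxy)-4-methoxybenzyl]-2,5-dihydrofuran-3-carboxylate | CCOC(=O)C1=C(Cc2ccc(OC)c(OCc3ccccc3)c2)COC1 | intermediate
10 | 4-[3-(benzyloxy)-4-methoxybenzyl]-2,5-dihydrofuran-3-carboxylic acid | OC(=O)C1=C(Cc2ccc(OC)c(OCc3ccccc3)c2)COC1 | intermediate
11 | (3S,4R)-4-[3-(benzyloxy)-4-methoxybenzyl]tetrahydrofuran-3-carboxylic acid (cis) | COc1ccc(C[C@H]2COC[C@H]2C(O)=O)cc1OCc1ccccc1 | intermediate
12 | {(3R,4R)-4-[3-(benzyloxy)-4-methoxybenzyl]tetrahydrofuran-3-yl}methanol (cis) | COc1ccc(C[C@H]2COC[C@H]2CO)cc1OCc1ccccc1 | intermediate
13 | (3S,4R)-4-[3-(benzyloxy)-4-methoxybenzyl]tetrahydrofuran-3-carbaldehyde (cis) | COc1ccc(C[C@H]2COC[C@H]2C=O)cc1OCc1ccccc1 | intermediate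
14 | [3-(benzyloxy)-4-methoxyphenyl]magnesium iodide (not isolated) | COc1ccc([Mg]I)cc1OCc1ccccc1 | intermediate
15 | (S)-[3-(benzyloxy)-4-methoxyphenyl]{(3S,4R)-4-[3-(benzyloxy)-4-methoxybenzyl]tetrahydrofuran-3-yl}methanol | COc1ccc(C[C@H]2COC[C@H]2[C@H](O)c2ccc(OC)c(OCc3ccccc3)c2)cc1OCc1ccccc1 | intermediate
16 | (S)-(3-hydroxy-4-methoxyphenyl)[(3S,4R)-4-(3-hydroxy-4-methoxybenzyl)tetrahydrofuran-3-yl]methanol | COc1ccc(C[C@H]2COC[C@H]2[C@H](O)c2ccc(OC)c(O)c2)cc1O | target

**Step count and risks**
Total steps: 9. Longest linear sequence: 9 (1 → 2 → 7 → 9 → 10 → 11 → 12 → 13 → 15 → 16); compound 2 is used a second time in step 8.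

Steps most likely to fail:

Step 2. Enolate 6 may add to further 4 (anionic oligomerisation) faster than the ring closes, or the arylpalladium species may couple directly with the terminal alkyne. Fallback, setting out from 2 and 3: the acceptor is changed to commercial diethyl 2-(ethoxymethylidene)propanedioate, which does not oligomerise. The same three-component protocol should give diethyl (4Z)-4-[3-(benzyloxy)-4-methoxybenzylidene]-2-ethoxydihydrofuran-3,3(2H)-dicarboxylate F1, which carries C2 at the acetal level as a temporary helper. Ionic reduction (Et3SiH, BF3·OEt2, CH2Cl2, −78 °C) then removes the ethoxy group through the oxocarbenium ion and comes back to the route at 7.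

Step 5. The tetrasubstituted alkene may be hydrogenated slowly or with poor discrimination between its two faces, and the sense of induction for this substitution pattern must be confirmed on the first run (the mirror-image ligand is the simple remedy if it is reversed). Fallback, setting out from 10: hydrogenation without chiral induction over 5% Rh/Al2O3 (H2, 5 bar, EtOAc) still adds syn and should give racemic cis-4-[3-(benzyloxy)-4-methoxybenzyl]tetrahydrofuran-3-carboxylic acid F2. This is resolved by crystallisation with 1-phenylethylamine as 1-phenylethylammonium (3S,4R)-4-[3-(benzyloxy)-4-methoxybenzyl]tetrahydrofuran-3-carboxylate F3; the amine antipode is chosen so that this salt is the less soluble one. Dilute HCl releases the acid and comes back to the route at 11.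

Step 8. Facial selectivity in the aryl addition may be only moderate, and the cis aldehyde may epimerise at C3 by enolisation before it is attacked. Fallback, setting out from 11: amide formation (MeNHOMe·HCl, EDC·HCl, HOBt, N-methylmorpholine, CH2Cl2, 0 °C) gives the Weinreb amide (3S,4R)-4-[3-(benzyloxy)-4-methoxybenzyl]-N-methoxy-N-methyltetrahydrofuran-3-carboxamide F4. Addition of 14 (THF, 0 °C) gives the ketone [3-(benzyloxy)-4-methoxyphenyl]{(3S,4R)-4-[3-(benzyloxy)-4-methoxybenzyl]tetrahydrofuran-3-yl}methanone F5. Simple hydride reagents would favour the other carbinol epimer here, so the face is imposed by reagent control with a Corey–Bakshi–Shibata reduction (the 2-methyl-CBS-oxazaborolidine antipode that gives the S carbinol, BH3·SMe2, THF, −20 °C, aryl as the large group), which comes back to the route at 15.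

**Further compounds**
F1 | step 2 | diethyl (4Z)-4-[3-(benzyloxy)-4-methoxybenzylidene]-2-ethoxydihydrofuran-3,3(2H)-dicarboxylate (racemic) | CCOC1OC/C(=C\c2ccc(OC)c(OCc3ccccc3)c2)C1(C(=O)OCC)C(=O)OCC
F2 | step 5 | racemic cis-4-[3-(benzyloxy)-4-methoxybenzyl]tetrahydrofuran-3-carboxylic acid | COc1ccc(C[C@H]2COC[C@H]2C(O)=O)cc1OCc1ccccc1.COc1ccc(C[C@@H]2COC[C@@H]2C(O)=O)cc1OCc1ccccc1
F3 | step 5 | 1-phenylethylammonium (3S,4R)-4-[3-(benzyloxy)-4-methoxybenzyl]tetrahydrofuran-3-carboxylate (the amine, a single enantiomer, is drawn without its configuration) | CC([NH3+])c1ccccc1.COc1ccc(C[C@H]2COC[C@H]2C([O-])=O)cc1OCc1ccccc1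
F4 | step 8 | (3S,4R)-4-[3-(benzyloxy)-4-methoxybenzyl]-N-methoxy-N-methyltetrahydrofuran-3-carboxamide | COc1ccc(C[C@H]2COC[C@H]2C(=O)N(C)OC)cc1OCc1ccccc1
F5 | step 8 | [3-(benzyloxy)-4-methoxyphenyl]{(3S,4R)-4-[3-(benzyloxy)-4-methoxybenzyl]tetrahydrofuran-3-yl}methanone | COc1ccc(C[C@H]2COC[C@H]2C(=O)c2ccc(OC)c(OCc3ccccc3)c2)cc1OCc1ccccc1
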